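The plan rests on disconnecting the aryl ether bond C8a–O1 of ring C. Since the 7-hydroxyl of ring A lies para to C4a and O1 sits on the neighbouring C8a, ring A can enter as a simple 4-hydroxyphenyl group, be dearomatised to its C4a para-quinol and be rebuilt with O1 in place. In a single flask the C2 hydroxyl adds to the dienone at C8a, which closes ring C, and the C4a hydroxyl departs as water, which returns ring A as the 7-phenol. The precursor is a hepta-O-benzyl 1,3,3-triarylpropanol whose third aryl group is that quinol; C4 and C2 are fixed beforehand by two independent chiral catalysts.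

Key step: step 10

Numbering: the upper flavan is O1, C2, C3, C4, C4a, C5–C8, C8a (rings A, B, C). The epigallocatechin unit carries primed atoms (rings D, E, F).

Remark on descriptors: the target is (2S,4R,2'R,3'R), with rings B and D trans on ring C. While C4a carries oxygen (hydroperoxide, quinol, bicyclic ketol, sulfamate) it outranks C8', so C4 is then formally S although nothing at C4 moves.

Assumption: the hand of the diene ligand in step 6 is defined by the face it must attack (Cβ Si). If the empirical model for chalcones points the other way, the equally available antipode is used.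

Step 1
Reactants: 1 (−)-epigallocatechin
Product: 2 penta-O-benzyl-(−)-epigallocatechin (all five phenols benzylated; C3' hydroxyl free)
Conditions: BnBr (5.5 equiv), K2CO3 (6 equiv), DMF, 0 °C to rt, Ar
Reagents that add atoms: benzyl bromide BrCc1ccccc1
Why: Williamson etherification, in which carbonate deprotonates only the five phenols so the C3' alcohol stays free, while the cold, oxygen-free medium protects the pyrogallol ring E and the base-sensitive C2' centre, and no stereocentre is touched.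

Step 2
Reactants: 2 penta-O-benzyl-(−)-epigallocatechin
Product: 3 hexa-O-benzyl-(−)-epigallocatechin
Conditions: NaH (1.5 equiv), BnBr (1.3 equiv), Bu4NI (cat.), DMF, 0 °C to rt
Reagents that add atoms: benzyl bromide BrCc1ccccc1
Why: Williamson etherification of the remaining secondary alkoxide; with every phenol capped there is no quinone methide path to C2' epimerisation, so (2'R,3'R) is retained.

Step 3
Reactants: 3 hexa-O-benzyl-(−)-epigallocatechin
Product: 4 8'-bromo-hexa-O-benzyl-epigallocatechin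
Conditions: NBS (1.0 equiv), CH2Cl2, −78 °C to 0 °C
Reagents that add atoms: N-bromosuccinimide O=C1CCC(=O)N1Br
Why: Electrophilic aromatic bromination; ring D is the most electron-rich arene, and in O-alkylated flavan-3-ols C8' reacts ahead of C6', so one equivalent at low temperature should mark C8' alone.

Step 4
Reactants: 4 8'-bromo-hexa-O-benzyl-epigallocatechin
Product: 6 hexa-O-benzyl-epigallocatechin-8'-carbaldehyde, via C8' aryllithium 5 (not isolated)
Conditions: n-BuLi (1.1 equiv), THF, −78 °C; DMF (3 equiv), −78 °C to 0 °C; H2O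
Reagents that add atoms: N,N-dimethylformamide CN(C)C=O
Why: Bromine–lithium exchange followed by Bouveault-type formylation carries the secured C8' regiochemistry into the aldehyde, the exchange at −78 °C being faster than any benzylic deprotonation.

Step 5
Reactants: 6 hexa-O-benzyl-epigallocatechin-8'-carbaldehyde; 7 1-[4-(benzyloxy)phenyl]ethanone
Product: 8 (E)-1-[4-(benzyloxy)phenyl]-3-(hexa-O-benzyl-epigallocatechin-8'-yl)prop-2-en-1-one
Conditions: KOH (2 equiv), EtOH/THF 1:1, rt to 40 °C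
Reagents that add atoms: none
Why: Claisen–Schmidt condensation; the non-enolisable aldehyde accepts the enolate of 7, and E1cB loss of water gives the thermodynamically preferred E-enone, as is routine for 2,4,6-trialkoxybenzaldehydes.

Step 6
Reactants: 8 (E)-enone; 9 [4-(tert-butyldimethylsilyloxy)phenyl]boronic acid
Product: 10 (3R)-1-[4-(benzyloxy)phenyl]-3-[4-(tert-butyldimethylsilyloxy)phenyl]-3-(hexa-O-benzyl-epigallocatechin-8'-yl)propan-1-one
Conditions: 9 (2.5 equiv), [RhCl(C2H4)2]2 (3 mol %), 2,5-diphenylbicyclo[2.2.2]octa-2,5-diene (Ph-bod*, 6.6 mol %, enantiomer directing to the Cβ Si face), KOH (10 mol %), dioxane/H2O 10:1, 50 °C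
Reagents that add atoms: none
Why: Hayashi–Miyaura reaction (rhodium-catalysed asymmetric 1,4-addition of an arylboronic acid to a chalcone-type enone, the established entry to diarylmethine centres); the aryl–rhodium species held by the chiral diene inserts the enone from the Cβ Si face and sets C4 as R under catalyst control, the nearest resident stereocentre C2' being four bonds away, and the near-neutral medium spares the aryl silyl ether.

Step 7
Reactants: 10 (3R)-ketone
Product: 11 (1S,3R)-1-[4-(benzyloxy)phenyl]-3-[4-(tert-butyldimethylsilyloxy)phenyl]-3-(hexa-O-benzyl-epigallocatechin-8'-yl)propan-1-ol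
Conditions: (R)-Me-CBS oxazaborolidine (20 mol %), BH3·SMe2 (1.0 equiv), THF, −20 °C; MeOH
Reagents that add atoms: none
Why: Corey–Bakshi–Shibata reduction; ring B acts as the large and the C3 methylene as the small ketone substituent, so the (R)-oxazaborolidine delivers hydride to the Re face and sets C2 as S independently of C4.

Step 8
Reactants: 11 (1S,3R)-silyl ether alcohol
Product: 12 (1S,3R)-1-[4-(benzyloxy)phenyl]-3-(4-hydroxyphenyl)-3-(hexa-O-benzyl-epigallocatechin-8'-yl)propan-1-ol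
Conditions: TBAF (1.1 equiv), AcOH (1.1 equiv), THF, 0 °C
Reagents that add atoms: none
Why: Fluoride-mediated desilylation, buffered with acetic acid so that neither the acid-labile 4-benzyloxybenzylic alcohol nor an air-sensitive phenolate is put at risk.

Step 9
Reactants: 12 (1S,3R)-phenol alcohol
Product: 14 C4a para-quinol of 12, via C4a hydroperoxide 13 (not isolated)
Conditions: O2 (1 atm), 5,10,15,20-tetraphenylporphyrin (1 mol %), white LED, CH2Cl2/MeOH 9:1, 0 °C; then Me2S (5 equiv), 0 °C to rt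
Reagents that add atoms: dioxygen O=O
Why: Dye-sensitised photooxygenation of a para-alkylphenol in a homogeneous organic medium suited to this lipophilic substrate; singlet oxygen adds para to the only free phenol without passing through a phenoxenium ion, so neither spiro-etherification by the C2 hydroxyl nor proton loss from C4 to a quinone methide should intervene, dimethyl sulfide reduces the O–O bond, and C4a is not stereogenic because its two enone arms are identical.

Step 10
Reactants: 14 C4a para-quinol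
Product: 18 hepta-O-benzyl target bearing the free 7-hydroxyl, via cis-fused ketol 15 (not isolated), via C4a sulfamate 16 (not isolated), via dienone tautomer 17 (not isolated)
Conditions: DBU (0.2 equiv), THF, 0 °C to rt; then Burgess reagent (1.2 equiv), rt to 50 °C
Reagents that add atoms: none
Why: DBU activates the C2 hydroxyl, which adds to the β-carbon C8a of either enone arm in a 6-exo-trig closure (C8a inside, C8 outside the new ring C) to give the cis-fused ketol 15. The Burgess reagent then sulfamoylates the only hydroxyl left, at C4a (16), and because cis fusion puts H8a on the same face as that oxygen, thermal syn elimination gives the push–pull dienone 17 (O1–C8a=C4a–C5=C6–C7=O), which enolises at C8 to the 7-phenol 18. The closest known chemistry is the intramolecular oxa-Michael addition of tethered alcohols to para-quinols and the dehydrative rearomatisation of quinol Michael adducts to meta-functionalised phenols, joined here to a standard Burgess dehydration of a tertiary alcohol. No lasting stereocentre is created: C4a and C8a are transient, both diastereotopic arms converge on one arene, and C2 (S) and C4 (R) persist because neither the C2–O nor the C4–H bond is broken. The step needs closure and dehydration without ionising the 4-benzyloxybenzylic C2–O bond, without heterolysis of C4–C4a toward a cation stabilised by ring D, and with loss of H8a rather than H4; the acid-free medium secures the first two, and the syn geometry, the vinylogous-ester stabilisation of 17 and the strain of a C4=C4a alkene wedged between the ortho substituents of ring D favour the third. All other oxygens are benzylated, so the dehydrating agent finds a single site, and it is held near one equivalent to spare the new phenol.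

Step 11
Reactants: 18 hepta-O-benzyl target bearing the free 7-hydroxyl
Product: 19 CNP0220331.1, (2S,4R)-4',7-dihydroxyflavan-(4→8')-(−)-epigallocatechin
Conditions: H2 (1 atm), Pd(OH)2/C, THF/MeOH 1:1, rt
Reagents that add atoms: none
Why: Catalytic hydrogenolysis of the seven benzyl ethers, the standard endgame for benzylated proanthocyanidins; in neutral solvent at 1 atm the O-benzyl groups should go well before the cyclic benzylic C2–O1 and C2'–O1' bonds, and no stereocentre is involved.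

Compound list

1 | (−)-epigallocatechin, (2'R,3'R) | Oc1cc(O)c2c(c1)O[C@H](c1cc(O)c(O)c(O)c1)[C@H](O)C2 | starting material
2 | penta-O-benzyl-(−)-epigallocatechin (5',7'-O of ring D and the three O of ring E benzylated, C3' hydroxyl free) | c3c(OCc9ccccc9)cc(OCc9ccccc9)c4c3O[C@H](c3cc(OCc9ccccc9)c(OCc9ccccc9)c(OCc9ccccc9)c3)[C@H](O)C4 | intermediate
3 | hexa-O-benzyl-(−)-epigallocatechin (C3' O-benzyl as well) | c3c(OCc9ccccc9)cc(OCc9ccccc9)c4c3O[C@H](c3cc(OCc9ccccc9)c(OCc9ccccc9)c(OCc9ccccc9)c3)[C@H](OCc9ccccc9)C4 | intermediate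
4 | 8'-bromo-hexa-O-benzyl-epigallocatechin | Brc3c(OCc9ccccc9)cc(OCc9ccccc9)c4c3O[C@H](c3cc(OCc9ccccc9)c(OCc9ccccc9)c(OCc9ccccc9)c3)[C@H](OCc9ccccc9)C4 | intermediate
5 | 8'-lithio-hexa-O-benzyl-epigallocatechin | [Li]c3c(OCc9ccccc9)cc(OCc9ccccc9)c4c3O[C@H](c3cc(OCc9ccccc9)c(OCc9ccccc9)c(OCc9ccccc9)c3)[C@H](OCc9ccccc9)C4 | intermediate
6 | hexa-O-benzyl-epigallocatechin-8'-carbaldehyde | O=Cc3c(OCc9ccccc9)cc(OCc9ccccc9)c4c3O[C@H](c3cc(OCc9ccccc9)c(OCc9ccccc9)c(OCc9ccccc9)c3)[C@H](OCc9ccccc9)C4 | intermediate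
7 | 1-[4-(benzyloxy)phenyl]ethanone | CC(=O)c1ccc(OCc2ccccc2)cc1 | starting material
8 | (E)-1-[4-(benzyloxy)phenyl]-3-(hexa-O-benzyl-epigallocatechin-8'-yl)prop-2-en-1-one | c9ccccc9COc1ccc(C(=O)/C=C/c3c(OCc9ccccc9)cc(OCc9ccccc9)c4c3O[C@H](c3cc(OCc9ccccc9)c(OCc9ccccc9)c(OCc9ccccc9)c3)[C@H](OCc9ccccc9)C4)cc1 | intermediate
9 | [4-(tert-butyldimethylsilyloxy)phenyl]boronic acid | CC(C)(C)[Si](C)(C)Oc1ccc(B(O)O)cc1 | starting material
10 | (3R)-1-[4-(benzyloxy)phenyl]-3-[4-(tert-butyldimethylsilyloxy)phenyl]-3-(hexa-O-benzyl-epigallocatechin-8'-yl)propan-1-one | c9ccccc9COc1ccc(C(=O)C[C@@H](c3c(OCc9ccccc9)cc(OCc9ccccc9)c4c3O[C@H](c3cc(OCc9ccccc9)c(OCc9ccccc9)c(OCc9ccccc9)c3)[C@H](OCc9ccccc9)C4)c3ccc(O[Si](C)(C)C(C)(C)C)cc3)cc1 | intermediate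
11 | (1S,3R)-propan-1-ol from 10 (flavan C2 S, C4 R) | c9ccccc9COc1ccc([C@@H](O)C[C@@H](c3c(OCc9ccccc9)cc(OCc9ccccc9)c4c3O[C@H](c3cc(OCc9ccccc9)c(OCc9ccccc9)c(OCc9ccccc9)c3)[C@H](OCc9ccccc9)C4)c3ccc(O[Si](C)(C)C(C)(C)C)cc3)cc1 | intermediate
12 | (1S,3R)-1-[4-(benzyloxy)phenyl]-3-(4-hydroxyphenyl)-3-(hexa-O-benzyl-epigallocatechin-8'-yl)propan-1-ol | c9ccccc9COc1ccc([C@@H](O)C[C@@H](c3c(OCc9ccccc9)cc(OCc9ccccc9)c4c3O[C@H](c3cc(OCc9ccccc9)c(OCc9ccccc9)c(OCc9ccccc9)c3)[C@H](OCc9ccccc9)C4)c3ccc(O)cc3)cc1 | intermediate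
13 | C4a hydroperoxide: ring A of 12 as 4-hydroperoxycyclohexa-2,5-dienone (C2 S, C4 formally S) | c9ccccc9COc1ccc([C@@H](O)C[C@@H](c3c(OCc9ccccc9)cc(OCc9ccccc9)c4c3O[C@H](c3cc(OCc9ccccc9)c(OCc9ccccc9)c(OCc9ccccc9)c3)[C@H](OCc9ccccc9)C4)C3(OO)C=CC(=O)C=C3)cc1 | intermediate
14 | C4a para-quinol: ring A of 12 as 4-hydroxycyclohexa-2,5-dienone (C2 S, C4 formally S) | c9ccccc9COc1ccc([C@@H](O)C[C@@H](c3c(OCc9ccccc9)cc(OCc9ccccc9)c4c3O[C@H](c3cc(OCc9ccccc9)c(OCc9ccccc9)c(OCc9ccccc9)c3)[C@H](OCc9ccccc9)C4)C3(O)C=CC(=O)C=C3)cc1 | intermediate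
15 | cis-fused ketol, 4a-hydroxy-2,3,4,4a,8,8a-hexahydrochromen-7-one with ring B on C2 and ring D on C4 (C4a and C8a transient, cis, configuration relative to C4 left open) | c9ccccc9COc1ccc([C@@H]2C[C@@H](c3c(OCc9ccccc9)cc(OCc9ccccc9)c4c3O[C@H](c3cc(OCc9ccccc9)c(OCc9ccccc9)c(OCc9ccccc9)c3)[C@H](OCc9ccccc9)C4)C3(O)C=CC(=O)CC3O2)cc1 | intermediate
16 | C4a O-sulfamate of 15, drawn as the neutral N-(methoxycarbonyl)sulfamate ester | c9ccccc9COc1ccc([C@@H]2C[C@@H](c3c(OCc9ccccc9)cc(OCc9ccccc9)c4c3O[C@H](c3cc(OCc9ccccc9)c(OCc9ccccc9)c(OCc9ccccc9)c3)[C@H](OCc9ccccc9)C4)C3(OS(=O)(=O)NC(=O)OC)C=CC(=O)CC3O2)cc1 | intermediate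
17 | dienone tautomer of 18, 3,4-dihydro-2H-chromen-7(8H)-one (C4a=C8a, C5=C6) | c9ccccc9COc1ccc([C@@H]2C[C@@H](c3c(OCc9ccccc9)cc(OCc9ccccc9)c4c3O[C@H](c3cc(OCc9ccccc9)c(OCc9ccccc9)c(OCc9ccccc9)c3)[C@H](OCc9ccccc9)C4)C3=C(O2)CC(=O)C=C3)cc1 | intermediate
18 | hepta-O-benzyl target, (2S,4R)-2-[4-(benzyloxy)phenyl]-4-(hexa-O-benzyl-epigallocatechin-8'-yl)chroman-7-ol | c9ccccc9COc1ccc([C@@H]2C[C@@H](c3c(OCc9ccccc9)cc(OCc9ccccc9)c4c3O[C@H](c3cc(OCc9ccccc9)c(OCc9ccccc9)c(OCc9ccccc9)c3)[C@H](OCc9ccccc9)C4)c3ccc(O)cc3O2)cc1 | intermediate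
19 | CNP0220331.1, (2S,4R,2'R,3'R) | Oc1ccc([C@@H]2C[C@@H](c3c(O)cc(O)c4c3O[C@H](c3cc(O)c(O)c(O)c3)[C@H](O)C4)c3ccc(O)cc3O2)cc1 | target

Total steps: 11. Longest linear sequence: 11 steps (1 to 19); 7 and 9 are purchased.

Steps most likely to fail

**1. Step 10.**
- Risk: ring closure may stay reversible, so that the dehydrating agent meets the C2 hydroxyl. The crowded C4a hydroxyl may be sulfamoylated only slowly. Elimination may run toward C4 with later unselective reprotonation, which would erode the C4 configuration.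
- Fallback, from 8 back to 18: ring C is closed at its other oxygen bond, O1–C2, by substitution with inversion. 4-Bromoresorcinol is silylated (TBSCl, imidazole, DMF) to 4-bromo-1,3-bis(tert-butyldimethylsilyloxy)benzene F1. Miyaura borylation (B2pin2, PdCl2(dppf), KOAc, dioxane) turns this into the pinacol boronate F2. The catalyst of step 6 adds it to 8 to give the (3R)-ketone F3, whose ring A is 2,4-bis(silyloxy)phenyl. (S)-Me-CBS/BH3·SMe2 gives the (1R,3R)-alcohol F4, and TBAF/AcOH frees the resorcinol alcohol F5. An intramolecular Mitsunobu etherification (PPh3, DIAD, THF, 0 °C), in which only the ortho phenol can reach C2, inverts C2 to S and delivers 18.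

**2. Step 6.**
- Risk: insertion at the β-carbon, which is electron-rich and shielded by two ortho alkoxy groups, may be so slow that protodeboronation consumes the boronic acid. The resident chirality may also oppose the ligand and lower facial selectivity.
- Fallback, from 6 back to 10: auxiliary-controlled organocopper addition. Doebner–Knoevenagel condensation of 6 with malonic acid (pyridine, piperidine, 90 °C) gives the (E)-cinnamic acid F6. Activation with pivaloyl chloride/Et3N, then (S)-4-phenyloxazolidin-2-one and LiCl, gives the N-enoyl imide F7. 4-(tert-Butyldimethylsilyloxy)phenylmagnesium bromide F8 is made from the commercial aryl bromide and Mg and is combined with CuBr·SMe2. It adds to the magnesium-chelated s-cis imide anti to the 4-phenyl group, that is to the Cβ Si face, to give the (3R)-imide adduct F9. AlMe3/MeNH(OMe)·HCl exchanges the auxiliary for the Weinreb amide F10, and commercial 4-benzyloxyphenylmagnesium bromide converts this into 10.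

**3. Step 9.**
- Risk: oxygen uptake by the neutral phenol may be slow, and sensitised oxidation of the electron-rich ring D may compete.
- Fallback, from 11 back to 14: two-electron oxidation with a trivalent iodine reagent after masking the C2 hydroxyl. TESCl/imidazole gives the C2 triethylsilyl ether F11. Cs2CO3 in DMF/H2O removes only the aryl silyl group to give the phenol F12. PhI(OAc)2 in MeCN/H2O at 0 °C engages the phenol oxygen by ligand exchange and so leaves rings D and E alone. Water is captured at C4a to give the silylated quinol F13, the masked C2 oxygen being unable to spirocyclise. TBAF/AcOH at 0 °C then frees 14. This cationic path carries its own risk of proton loss from C4, which is why it stands only in reserve.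

Further compounds

F1 | step 10 | 4-bromo-1,3-bis(tert-butyldimethylsilyloxy)benzene | CC(C)(C)[Si](C)(C)Oc1ccc(Br)c(O[Si](C)(C)C(C)(C)C)c1
F2 | step 10 | 2-[2,4-bis(tert-butyldimethylsilyloxy)phenyl]-4,4,5,5-tetramethyl-1,3,2-dioxaborolane | CC(C)(C)[Si](C)(C)Oc1ccc(B2OC(C)(C)C(C)(C)O2)c(O[Si](C)(C)C(C)(C)C)c1
F3 | step 10 | (3R)-1-[4-(benzyloxy)phenyl]-3-[2,4-bis(tert-butyldimethylsilyloxy)phenyl]-3-(hexa-O-benzyl-epigallocatechin-8'-yl)propan-1-one | c9ccccc9COc1ccc(C(=O)C[C@@H](c3c(OCc9ccccc9)cc(OCc9ccccc9)c4c3O[C@H](c3cc(OCc9ccccc9)c(OCc9ccccc9)c(OCc9ccccc9)c3)[C@H](OCc9ccccc9)C4)c3ccc(O[Si](C)(C)C(C)(C)C)cc3O[Si](C)(C)C(C)(C)C)cc1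
F4 | step 10 | (1R,3R)-propan-1-ol from F3 | c9ccccc9COc1ccc([C@H](O)C[C@@H](c3c(OCc9ccccc9)cc(OCc9ccccc9)c4c3O[C@H](c3cc(OCc9ccccc9)c(OCc9ccccc9)c(OCc9ccccc9)c3)[C@H](OCc9ccccc9)C4)c3ccc(O[Si](C)(C)C(C)(C)C)cc3O[Si](C)(C)C(C)(C)C)cc1
F5 | step 10 | (1R,3R)-1-[4-(benzyloxy)phenyl]-3-(2,4-dihydroxyphenyl)-3-(hexa-O-benzyl-epigallocatechin-8'-yl)propan-1-ol | c9ccccc9COc1ccc([C@H](O)C[C@@H](c3c(OCc9ccccc9)cc(OCc9ccccc9)c4c3O[C@H](c3cc(OCc9ccccc9)c(OCc9ccccc9)c(OCc9ccccc9)c3)[C@H](OCc9ccccc9)C4)c3ccc(O)cc3O)cc1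
F6 | step 6 | (E)-3-(hexa-O-benzyl-epigallocatechin-8'-yl)prop-2-enoic acid | OC(=O)/C=C/c3c(OCc9ccccc9)cc(OCc9ccccc9)c4c3O[C@H](c3cc(OCc9ccccc9)c(OCc9ccccc9)c(OCc9ccccc9)c3)[C@H](OCc9ccccc9)C4
F7 | step 6 | (4S)-3-[(E)-3-(hexa-O-benzyl-epigallocatechin-8'-yl)prop-2-enoyl]-4-phenyloxazolidin-2-one | O=C1OC[C@H](c2ccccc2)N1C(=O)/C=C/c3c(OCc9ccccc9)cc(OCc9ccccc9)c4c3O[C@H](c3cc(OCc9ccccc9)c(OCc9ccccc9)c(OCc9ccccc9)c3)[C@H](OCc9ccccc9)C4
F8 | step 6 | 4-(tert-butyldimethylsilyloxy)phenylmagnesium bromide | CC(C)(C)[Si](C)(C)Oc1ccc([Mg]Br)cc1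
F9 | step 6 | (4S)-3-[(3R)-3-[4-(tert-butyldimethylsilyloxy)phenyl]-3-(hexa-O-benzyl-epigallocatechin-8'-yl)propanoyl]-4-phenyloxazolidin-2-one | O=C1OC[C@H](c2ccccc2)N1C(=O)C[C@@H](c3c(OCc9ccccc9)cc(OCc9ccccc9)c4c3O[C@H](c3cc(OCc9ccccc9)c(OCc9ccccc9)c(OCc9ccccc9)c3)[C@H](OCc9ccccc9)C4)c3ccc(O[Si](C)(C)C(C)(C)C)cc3
F10 | step 6 | (3R)-N-methoxy-N-methyl-3-[4-(tert-butyldimethylsilyloxy)phenyl]-3-(hexa-O-benzyl-epigallocatechin-8'-yl)propanamide | CON(C)C(=O)C[C@@H](c3c(OCc9ccccc9)cc(OCc9ccccc9)c4c3O[C@H](c3cc(OCc9ccccc9)c(OCc9ccccc9)c(OCc9ccccc9)c3)[C@H](OCc9ccccc9)C4)c3ccc(O[Si](C)(C)C(C)(C)C)cc3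
F11 | step 9 | C2 O-triethylsilyl ether of 11 | c9ccccc9COc1ccc([C@@H](O[Si](CC)(CC)CC)C[C@@H](c3c(OCc9ccccc9)cc(OCc9ccccc9)c4c3O[C@H](c3cc(OCc9ccccc9)c(OCc9ccccc9)c(OCc9ccccc9)c3)[C@H](OCc9ccccc9)C4)c3ccc(O[Si](C)(C)C(C)(C)C)cc3)cc1
F12 | step 9 | C2 O-triethylsilyl ether of 12 | c9ccccc9COc1ccc([C@@H](O[Si](CC)(CC)CC)C[C@@H](c3c(OCc9ccccc9)cc(OCc9ccccc9)c4c3O[C@H](c3cc(OCc9ccccc9)c(OCc9ccccc9)c(OCc9ccccc9)c3)[C@H](OCc9ccccc9)C4)c3ccc(O)cc3)cc1
F13 | step 9 | C2 O-triethylsilyl ether of 14 | c9ccccc9COc1ccc([C@@H](O[Si](CC)(CC)CC)C[C@@H](c3c(OCc9ccccc9)cc(OCc9ccccc9)c4c3O[C@H](c3cc(OCc9ccccc9)c(OCc9ccccc9)c(OCc9ccccc9)c3)[C@H](OCc9ccccc9)C4)C3(O)C=CC(=O)C=C3)cc1
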